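(The earlier runs and the new flask were generated by integration with made-up constants, noise included.)

- Scaling a rate by the catalyst you weighed in is the trap when an impurity may bind it one to one.

all flasks: substrate 0.050 M
- eta: partner 0.065 M; free catalyst 1.2 mM; impurity 0.86 mM; temperature 0 °C; run made earlier
- delta: partner 0.065 M; free catalyst 5 mM; impurity 0.86 mM; temperature 12 °C; run made earlier
- gamma: partner 0.065 M; free catalyst 2.5 mM; impurity 1.3 mM; temperature 0 °C; run made earlier
- violet: partner 0.0650 M; free catalyst 2.5 mM; impurity 0.86 mM; temperature 5 °C; time 5.0 d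
- amber: partner 0.0650 M; free catalyst 2.5 mM; impurity 0.86 mM; temperature 20 °C; time 5.0 d

| run | time / d | catalyst intermediate B / % | catalyst intermediate C / % | target / % | substrate / % |
|---|---|---|---|---|---|
| eta | 1.04 | 1.4 | 0.5 | 1.3 | 98.4 |
| eta | 2.08 | 0 | 0.4 | 2.0 | 97.1 |
| eta | 3.00 | 0 | 0.5 | 3.0 | 96.0 |
| eta | 4.00 | 0.1 | 0 | 3.4 | 95.8 |
| delta | 0.333 | 1.9 | 2.0 | 18.2 | 77.9 |
| delta | 0.833 | 0.6 | 2.1 | 39.5 | 55.8 |
| delta | 1.67 | 2.2 | 0.2 | 64.0 | 32.0 |
| delta | 4.00 | 0 | 0.5 | 92.2 | 7.3 |
| gamma | 1.04 | 0.4 | 0.9 | 3.4 | 94.9 |
| gamma | 2.08 | 0.2 | 1.8 | 5.8 | 91.3 |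
| gamma | 3.00 | 0.5 | 0.8 | 9.0 | 89.7 |
| gamma | 4.00 | 1.0 | 0 | 12.4 | 87.2 |

(standard deviation of a reading: 0.5 percentage points)

1. which of these there is most of at the end, counted by the substrate in it, violet (substrate / target / catalyst intermediate B / catalyst intermediate C)
2. which of these there is most of at the end, counted by the substrate in it, amber (substrate / target / catalyst intermediate B / catalyst intermediate C)
3. amount of the one of these that there is most of at the end, in percent of the substrate charged, violet
4. amount of the one of these that there is most of at the end, in percent of the substrate charged, amber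



- Treat the impurity as a correction to the catalyst charge and compute only that. For violet and amber it gives 65.6 %: call this the working share, the fraction of the catalyst charge left once each impurity has taken one catalyst.
- The first way to test it uses charges alone. Eta has a working share of 28.3 % and gamma 48.0 %, so with share times charge, gamma holds 3.53 times the working catalyst of eta.
- The second way uses readings alone. After 4.00 d, target reads 3.4 % in eta and 12.4 % in gamma, a ratio of 3.65.
- The two meet: the charge ratio times eta's reading gives 12.0 %, against gamma's reading of 12.4 %, inside a scatter of 0.5 percentage points.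
- The bare weighed charges give a ratio of 2.08, less than the readings show, so that is the reckoning that cheats. You carry 1.64 mM of working catalyst into violet and into amber.
- The forecast, resting on “the impurity titrating catalyst”, puts substrate ahead in violet at 65 % and target ahead in amber at 94 %.
- Violet gives substrate at 66.8 %, and amber gives target at 77.0 %, so the forecast stands 17 points too high on amber.

    substrate + free catalyst ⇌ catalyst intermediate A (K = 9.60 M⁻¹, k = 0.650 M⁻¹ min⁻¹, Ea = 60.0 kJ mol⁻¹, ΔH = 0 kJ mol⁻¹)
    catalyst intermediate A → catalyst intermediate B (k = 0.0260 min⁻¹, Ea = 87.0 kJ mol⁻¹)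
    partner + catalyst intermediate B ⇌ catalyst intermediate C (K = 64.0 M⁻¹, k = 0.390 M⁻¹ min⁻¹, Ea = 53.0 kJ mol⁻¹, ΔH = −32.0 kJ mol⁻¹)
    catalyst intermediate C → free catalyst + target (k = 0.00490 min⁻¹, Ea = 98.0 kJ mol⁻¹)
    free catalyst + impurity → spent catalyst A (k = 66.0 M⁻¹ min⁻¹, Ea = 49.0 kJ mol⁻¹)
    partner + free catalyst → spent catalyst B (k = 0.00750 M⁻¹ min⁻¹, Ea = 55.0 kJ mol⁻¹)
    (constants at 5 °C)

- Amber ends with more target than violet, 77.0 % against 32.2 %, and the difference in temperature is the main reason for that gap. At 5.00 d, amber has impurity at 0 % and spent catalyst A at 34.4 % of the catalyst charge, beside the 34.4 % that the working share took off. But partner takes free catalyst too: by 5.00 d, spent catalyst B holds 60.2 % of amber's catalyst charge, out of a working share of 65.6 %. Taking that reaction away lifts amber's target from 77.0 % to >99.9 %, which is part of the account. The neighbour of violet with 0.010 M of free catalyst has a working share of 91.4 %, shows spent catalyst A at 8.60 % of its catalyst charge, and ends at 97.7 % target.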